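The runs come from a simulation for an exercise; noise was put on by code.

**The leftover.** In the eta run, the reading left 70.0% of the charge not yet counted as target after 3.00 h, and I asked how long that flask needed for the whole charge at its early pace.

| flask | starting material | second substrate | free catalyst | remark | time |
|---|---|---|---|---|---|
| eta | 10 mM | 20 mM | 1 mM | run made earlier |  |
| delta | 10 mM | 20 mM | 1.4 mM | run made earlier |  |
| zeta | 10 mM | 20 mM | 2.2 mM | run made earlier |  |
| epsilon | 10 mM | 40 mM | 1 mM | run made earlier |  |
| north | 10 mM | 20.0 mM | 1.0 mM | one stirred flow tank at steady state, fed with the mixture as stated, mean residence time 5.0 h |  |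
| west | 10 mM | 20.0 mM | 1.0 mM | a closed flask charged with all of it at once and left for 5.0 h | 5.0 h |
| south-east | 10 mM | 20.0 mM | 1.0 mM | one stirred flow tank at steady state, fed with the mixture as stated, mean residence time 50.0 h |  |
| north-east | 10 mM (fed, over 2.50 h) | 20.0 mM | 1.0 mM | all but starting material at the start; starting material goes in evenly over 2.50 h, the run ends at 5.0 h | 5.0 h |

| run | time / h | target / % |
|---|---|---|
| eta | 0.250 | 3 |
| eta | 0.417 | 0 |
| eta | 0.833 | 5 |
| eta | 1.50 | 15 |
| eta | 3.00 | 30 |
| delta | 0.417 | 10 |
| delta | 0.833 | 8 |
| delta | 1.33 | 22 |
| delta | 2.50 | 31 |
| delta | 5.00 | 60 |
| zeta | 0.417 | 10 |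
| zeta | 1.33 | 27 |
| zeta | 2.50 | 51 |
| zeta | 4.00 | 71 |
| zeta | 5.00 | 81 |
| epsilon | 0.417 | 2 |
| epsilon | 0.833 | 5 |
| epsilon | 1.33 | 7 |
| epsilon | 2.50 | 16 |
| epsilon | 5.00 | 32 |

(scatter of a reading: 2 percentage points)

- the stated concentrations are those of everything mixed, before any reaction; amounts are the same in each set-up
- the numbers in the tables scatter by 2 percentage points (one standard deviation)
- candidate steps: starting material + free catalyst <-> catalyst intermediate A; catalyst intermediate B -> free catalyst + second product; starting material -> uncatalysed product; second substrate + free catalyst <-> catalyst intermediate B; catalyst intermediate A -> free catalyst + target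
- the feed brings no volume worth counting
- the earlier runs were made in a closed, stirred flask

- the set-up with the highest amount of target at the outlet or at the end, in percent of the starting material put in ("none" if the first two lie within 2 percentage points) (north / west / south-east / north-east / none)
- amount of target at the outlet or at the end, in percent of the starting material put in, north
- amount of target at the outlet or at the end, in percent of the starting material put in, west
- amount of target at the outlet or at the end, in percent of the starting material put in, south-east
- amount of target at the outlet or at the end, in percent of the starting material put in, north-east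

**Clearing time.** Dividing 3.00 h by the reading of 30% gave 10.0 h, my clearing time: the time to make the whole charge into target at the early pace, here with [free catalyst] at 1 mM and [second substrate] at 20 mM. It is a reading and carries the scatter.

**Near twin.** The epsilon run differed from eta in [second substrate] alone, 40 mM against 20 mM. Its 32% at 5.00 h gave a clearing time of 15.6 h, longer than eta's. I read this as second substrate competing for free catalyst, because with the same catalyst charge the readings put epsilon at 64.1% of eta's pace.

**The drift.** I scaled the clearing time to zeta's 2.2 mM of free catalyst, which gave 4.55 h. Zeta read 51% at 2.50 h against a steady 54.9%, and 81% at 5.00 h against a steady 110%, so the readings fell behind the steady line late in the zeta run.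

**My reckoning.** West had 0.500 clearing times, so a steady pace gave 50.0%, and I expected somewhat less. South-east had 5.00 clearing times, more than west, so I put it first.

**The forecast.** It gave 41% for north, 47% for west, 89% for south-east and 39% for north-east, with south-east best, saying “The runs fit competitive saturation kinetics”. Its west lay below my steady figure.

**The result.** South-east gave 84.4% and was best, against 40.9% for north, 45.9% for west and 39.5% for north-east. Its outlet also held 10.7% of uncatalysed product. West reached 91.8% of the steady-pace figure.

    starting material + free catalyst ⇌ catalyst intermediate A (K = 140 M⁻¹, k = 700 M⁻¹ h⁻¹)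
    catalyst intermediate B → free catalyst + second product (k = 4.30 h⁻¹)
    starting material → uncatalysed product (k = 0.0460 h⁻¹)
    second substrate + free catalyst ⇌ catalyst intermediate B (K = 110 M⁻¹, k = 12000 M⁻¹ h⁻¹)
    catalyst intermediate A → free catalyst + target (k = 7.00 h⁻¹)

**Second flask.** With 4.0 mM of free catalyst in the north-east recipe, the clearing time scaled to 2.50 h, so the run had 2.00 clearing times. That flask gave 94.3% of target, with 4.23% of uncatalysed product.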